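**Retrosynthetic overview**

1. The target is a (3S)-isoflavanone. The route rests on ring B (C1'–C6'), which carries four contiguous groups: the bond to C3 at C1', OMe at C2', the (E)-3-methylbut-1-enyl chain at C3' and OH at C4'.
2. Ring B is built, not substituted. Light-induced Wolff rearrangement of an acyclic α-diazo vinyl ketone gives a vinylketene, which is annulated with a 1-methoxy enyne ([2+2], 4π opening, 6π closure). This forms C1'–C2', C3'–C4' and C4'–C5' and gives an allyl arylacetate.
3. Ring A comes from resorcinol as a symmetric 4-prenyl-3,5-bis(MOM-oxy)phenol. Its ortho-formylation fixes the prenyl group at C6 by symmetry.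
4. Ring C is closed last. The 2-arylacrylate made from the arylacetate is joined to the ring-A salicylaldehyde by oxa-Michael addition (O1–C2) and aldol closure (C3–C4), then oxidised to the allyl β-keto ester.
5. C3 is set by Pd/phosphinooxazoline decarboxylative protonation of that ester, and MOM removal ends the route. Ring order: B, then C onto preformed A.

Key step: step 8

Remark 1: by CIP rules (C4 > C2 > C1' > H) the given SMILES is the 3S enantiomer; MOM protection does not change the descriptor.
Remark 2: a 2-hydroxyaryl β-keto allyl ester would lactonise to a 3-aryl-4-hydroxycoumarin, so O1–C2 is made before C4 becomes a ketone; everything before step 17 is racemic or achiral.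
Remark 3: the enantiomer of t-BuPHOX [4-tert-butyl-2-(2-diphenylphosphinophenyl)-4,5-dihydrooxazole] is chosen to give the 3S product with Meldrum's acid as proton donor; a pilot run shows the sense of induction.

**Route**

Step 1
Reactants: 1 succinic anhydride; 2 allyl alcohol
Product: 3 4-(allyloxy)-4-oxobutanoic acid
Conditions: 2 (1.1 equiv), DMAP (5 mol%), toluene, 80 °C
Reagents that add atoms: none
Why: Alcoholysis of a cyclic anhydride (nucleophilic acyl substitution) stops at the half-ester because the carboxylate that forms is no longer electrophilic.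

Step 2
Reactants: 3 4-(allyloxy)-4-oxobutanoic acid
Product: 5 allyl 4-[methoxy(methyl)amino]-4-oxobutanoate, via acyl imidazolide 4 (not isolated)
Conditions: 1,1'-carbonyldiimidazole (1.1 equiv), CH2Cl2, 0 °C → rt; then MeNH(OMe)·HCl (1.2 equiv), rt
Reagents that add atoms: N,O-dimethylhydroxylamine hydrochloride, CNOC.Cl
Why: Weinreb amide formation through the acyl imidazolide is a standard amide coupling that leaves the allyl ester untouched.

Step 3
Reactants: 5 allyl 4-[methoxy(methyl)amino]-4-oxobutanoate; 6 vinylmagnesium bromide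
Product: 7 allyl 4-oxohex-5-enoate
Conditions: 6 (1.15 equiv), THF, −40 → −10 °C; cannulated into cold 1 M HCl; used without storage
Reagents that add atoms: none
Why: Weinreb ketone synthesis, in which the chelated tetrahedral adduct resists over-addition and forms faster than attack on the allyl ester, while the acidic inverse quench protonates the released N,O-dimethylhydroxylamine before it can add to the vinyl ketone.

Step 4
Reactants: 7 allyl 4-oxohex-5-enoate
Product: 9 allyl 3-diazo-4-oxohex-5-enoate, via trifluoroacetyl ketone 8 (not isolated)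
Conditions: 7 added slowly to LiN(SiMe3)2 (1.1 equiv), THF, −78 °C; CF3CO2CH2CF3 (1.2 equiv), −78 °C; dilute HCl work-up; then MeSO2N3 (1.5 equiv), Et3N (1.5 equiv), H2O (1 equiv), MeCN, rt; product kept cold, dilute and dark
Reagents that add atoms: methanesulfonyl azide, CS(=O)(=O)N=[N+]=[N-]
Why: Detrifluoroacetylative (Regitz-type deacylative) diazo transfer, in which kinetic deprotonation at −78 °C takes the only ketone α-CH2 (more acidic than the ester α-CH2 and, under inverse addition, faster than Michael addition), trifluoroacetylation activates that carbon for diazo transfer from the sulfonyl azide, and the trifluoroacetyl group leaves as the N-acylsulfonamide.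

Step 5
Reactants: 10 3-methylbut-1-yne
Product: 12 (E)-1-iodo-3-methylbut-1-ene, via alkenylzirconocene chloride 11 (not isolated)
Conditions: Cp2Zr(H)Cl (1.1 equiv), CH2Cl2, 0 °C → rt; I2 (1.1 equiv), 0 °C; kept as a pentane solution
Reagents that add atoms: iodine, II
Why: Hydrozirconation of a terminal alkyne is a syn addition that puts zirconium on the terminal carbon, and iodinolysis of the C–Zr bond goes with retention, so the E iodide results.

Step 6
Reactants: 13 trichloroethylene
Product: 14 (E)-1,2-dichloro-1-methoxyethene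
Conditions: KOMe (1.0 equiv), THF, −50 °C → rt, closed system behind a shield
Reagents that add atoms: potassium methoxide, C[O-].[K+]
Why: Base-induced elimination to dichloroacetylene followed by anti addition of methoxide (elimination–addition) is the established entry to 1,2-dichlorovinyl ethers.

Step 7
Reactants: 14 (E)-1,2-dichloro-1-methoxyethene; 12 (E)-1-iodo-3-methylbut-1-ene
Product: 17 (E)-1-methoxy-5-methylhex-3-en-1-yne, via lithium methoxyacetylide 15 (not isolated), via methoxyethynylzinc chloride 16 (not isolated)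
Conditions: n-BuLi (2.1 equiv), Et2O, −78 → −40 °C; ZnCl2 (1.1 equiv, THF), −40 → 0 °C; 12 (0.9 equiv), Pd(PPh3)4 (3 mol%), 0 °C → rt; base-washed silica, stored cold
Reagents that add atoms: none
Why: n-BuLi converts the dichlorovinyl ether into the lithium alkoxyacetylide (elimination, then Cl/Li exchange), and Negishi coupling of the derived alkynylzinc chloride with the alkenyl iodide forms the C(sp)–C(sp2) bond with retention of the E geometry under neutral conditions that the acid-sensitive ynol ether tolerates.

Step 8
Reactants: 9 allyl 3-diazo-4-oxohex-5-enoate; 17 (E)-1-methoxy-5-methylhex-3-en-1-yne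
Product: 22 allyl 2-[4-hydroxy-2-methoxy-3-[(E)-3-methylbut-1-enyl]phenyl]acetate, via vinylketene 18 (not isolated), via vinylcyclobutenone 19 (not isolated), via dienylketene 20 (not isolated), via cyclohexadienone 21 (not isolated)
Conditions: 9 (0.1 M) added over 2 h to 17 (2.0 equiv) in degassed ClCH2CH2Cl, 405 nm LEDs, 15 °C, argon; when N2 evolution stops, 80 °C in the dark, 3 h; excess 17 recovered
Reagents that add atoms: none
Why: Excitation at 405 nm, where only the diazo ketone absorbs so that the E double bonds of 17 and of the product are not isomerised, expels N2 and the vinyl group migrates (Wolff rearrangement) to give vinylketene 18, whose α-carbon carries the CH2CO2allyl chain. The ynol ether then adds in a regioselective [2+2] cycloaddition, its nucleophilic alkenyl-bearing carbon bonding to the ketene carbonyl carbon and its methoxy-bearing carbon to the ketene α-carbon, to give 4-vinylcyclobutenone 19. Warming opens 19 by 4π electrocyclic ring opening to dienylketene 20, which closes ring B by thermal 6π electrocyclisation (ketene carbon to the vinyl terminus) and tautomerises from 21 to phenol 22; the closest known reaction type is the diazo ketone variant of the Danheiser benzannulation with alkoxyalkynes. The bonds C1'–C2', C3'–C4' and C4'–C5' are formed and no stereocentre is created. The step needs three selectivities: the [2+2] regiochemistry, secured by the polarisation of the ynol ether; vinyl migration over 1,2-hydrogen shift from the neighbouring CH2, favoured by direct excitation at low temperature; and capture of 18 by the alkyne over dimerisation, secured by slow addition of 9 to excess 17.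

Step 9
Reactants: 22 allyl 2-[4-hydroxy-2-methoxy-3-[(E)-3-methylbut-1-enyl]phenyl]acetate
Product: 23 allyl 2-[2-methoxy-4-(methoxymethoxy)-3-[(E)-3-methylbut-1-enyl]phenyl]acetate
Conditions: MeOCH2Cl (1.5 equiv), i-Pr2NEt (2.0 equiv), CH2Cl2, 0 °C → rt
Reagents that add atoms: chloromethyl methyl ether, COCCl
Why: Williamson-type O-alkylation gives a MOM ether that masks the acidic phenol through the base-mediated and Pd-catalysed steps and can be removed at the end without base.

Step 10
Reactants: 23 allyl 2-[2-methoxy-4-(methoxymethoxy)-3-[(E)-3-methylbut-1-enyl]phenyl]acetate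
Product: 25 allyl 2-[2-methoxy-4-(methoxymethoxy)-3-[(E)-3-methylbut-1-enyl]phenyl]prop-2-enoate, via hydroxymethyl ester 24 (not isolated)
Conditions: (CH2O)n (3 equiv), K2CO3 (1.5 equiv), n-Bu4NI (5 mol%), toluene, 80 °C
Reagents that add atoms: paraformaldehyde (as formaldehyde), C=O
Why: α-Methylenation of an arylacetate by aldol addition to formaldehyde and E1cB dehydration is the standard route to 2-arylacrylates.

Step 11
Reactants: 26 resorcinol
Product: 27 1,3-bis(methoxymethoxy)benzene
Conditions: MeOCH2Cl (2.5 equiv), i-Pr2NEt (3.0 equiv), CH2Cl2, 0 °C → rt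
Reagents that add atoms: chloromethyl methyl ether, COCCl
Why: Double Williamson-type O-alkylation installs the two MOM ethers that act as ortho-directing groups in the next step and later protect O5 and O7.

Step 12
Reactants: 27 1,3-bis(methoxymethoxy)benzene; 28 prenyl bromide
Product: 30 1,3-bis(methoxymethoxy)-2-(3-methylbut-2-enyl)benzene, via aryllithium 29 (not isolated)
Conditions: n-BuLi (1.1 equiv), THF, 0 °C → rt; CuI (10 mol%), 28 (1.2 equiv), −78 °C → rt
Reagents that add atoms: none
Why: Directed ortho-metalation occurs at the position flanked by both MOM ethers, and copper-mediated allylic substitution at the primary carbon of prenyl bromide gives the 2-prenyl arene.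

Step 13
Reactants: 30 1,3-bis(methoxymethoxy)-2-(3-methylbut-2-enyl)benzene
Product: 32 3,5-bis(methoxymethoxy)-4-(3-methylbut-2-enyl)phenol, via arylboronate 31 (not isolated)
Conditions: [Ir(OMe)(cod)]2 (1.5 mol%), 4,4'-di-tert-butyl-2,2'-bipyridine (3 mol%), B2pin2 (0.6 equiv), THF, 80 °C; then 30% H2O2, aq NaOH, 0 °C
Reagents that add atoms: hydrogen peroxide, OO
Why: Iridium-catalysed C–H borylation is sterically controlled and takes the only ring C–H without an ortho substituent (para to the prenyl group), and oxidation of the arylboronate with alkaline hydrogen peroxide, which does not epoxidise the trisubstituted alkene, gives the symmetric phenol.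

Step 14
Reactants: 32 3,5-bis(methoxymethoxy)-4-(3-methylbut-2-enyl)phenol
Product: 34 6-hydroxy-2,4-bis(methoxymethoxy)-3-(3-methylbut-2-enyl)benzaldehyde, via salicyl alcohol 33 (not isolated)
Conditions: MgCl2 (2 equiv), Et3N (4 equiv), (CH2O)n (6 equiv), MeCN, reflux
Reagents that add atoms: paraformaldehyde (as formaldehyde), C=O
Why: Magnesium-mediated ortho-formylation of phenols (Casnati–Skattebøl reaction) delivers formaldehyde only ortho to the free OH through the magnesium phenoxide, and because the two ortho positions are equivalent the aldehyde carbon (later C4) ends up between the free OH (later O1) and the MOM ether next to the prenyl group (later O5).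

Step 15
Reactants: 25 allyl 2-[2-methoxy-4-(methoxymethoxy)-3-[(E)-3-methylbut-1-enyl]phenyl]prop-2-enoate; 34 6-hydroxy-2,4-bis(methoxymethoxy)-3-(3-methylbut-2-enyl)benzaldehyde
Product: 36 allyl 4-hydroxy-3-[2-methoxy-4-(methoxymethoxy)-3-[(E)-3-methylbut-1-enyl]phenyl]-5,7-bis(methoxymethoxy)-6-(3-methylbut-2-enyl)chromane-3-carboxylate (racemic diastereomer mixture), via aryl ether aldehyde 35 (not isolated)
Conditions: 25 (1.1 equiv), Cs2CO3 (30 mol%), MeCN, rt → 40 °C
Reagents that add atoms: none
Why: Domino oxa-Michael/intramolecular aldol reaction, in which the caesium phenoxide of 34 adds to the CH2 terminus of the 2-arylacrylate and the aryl-stabilised ester enolate closes the six-membered ring onto the neighbouring aldehyde (6-exo-trig), so that O1–C2 and C3–C4 form without a free 2-hydroxyaryl β-keto ester; the two new stereocentres form without control, C4 being erased in step 16 and C3 reset in step 17.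

Step 16
Reactants: 36 allyl 4-hydroxy-3-aryl-5,7-bis(methoxymethoxy)-6-(3-methylbut-2-enyl)chromane-3-carboxylate (aryl as in 25)
Product: 37 allyl 3-[2-methoxy-4-(methoxymethoxy)-3-[(E)-3-methylbut-1-enyl]phenyl]-5,7-bis(methoxymethoxy)-6-(3-methylbut-2-enyl)-4-oxochromane-3-carboxylate (racemic)
Conditions: Dess–Martin periodinane (1.5 equiv), pyridine (3 equiv), CH2Cl2, 0 °C → rt
Reagents that add atoms: none
Why: Dess–Martin oxidation of the benzylic secondary alcohol under buffered, non-basic conditions gives the β-keto ester without retro-aldol cleavage and converges both diastereomers.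

Step 17
Reactants: 37 allyl 3-aryl-5,7-bis(methoxymethoxy)-6-(3-methylbut-2-enyl)-4-oxochromane-3-carboxylate (racemic)
Product: 38 (3S)-3-[2-methoxy-4-(methoxymethoxy)-3-[(E)-3-methylbut-1-enyl]phenyl]-5,7-bis(methoxymethoxy)-6-(3-methylbut-2-enyl)chroman-4-one
Conditions: Pd2(dba)3 (5 mol%), t-BuPHOX (12.5 mol%, antipode giving 3S), Meldrum's acid (2.5 equiv), 1,4-dioxane, 40 °C
Reagents that add atoms: none
Why: Palladium-catalysed decarboxylative asymmetric protonation, in which zerovalent palladium ionises the allyl ester, CO2 is lost and the enolate held in the chiral Pd–phosphinooxazoline environment is protonated on one face by Meldrum's acid (which also takes up the allyl group), so that C3 (S) is set under ligand control, helped by the ortho-methoxy group that twists the aryl ring out of the enolate plane.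

Step 18
Reactants: 38 (3S)-tris-MOM isoflavanone
Product: 39 (3S)-5,7-dihydroxy-3-[4-hydroxy-2-methoxy-3-[(E)-3-methylbut-1-enyl]phenyl]-6-(3-methylbut-2-enyl)chroman-4-one (CNP0289142.1)
Conditions: NaHSO4·SiO2, CH2Cl2, rt; filtered and concentrated cold as soon as conversion is complete
Reagents that add atoms: none
Why: Acid-catalysed acetal hydrolysis of the three aryl MOM ethers on a weakly acidic solid support at room temperature is chosen so that neither enolisation at C3 (racemisation) nor protonation of the prenyl or styrenyl double bonds should compete.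

**Compound list**

1 | succinic anhydride | O=C1CCC(=O)O1 | starting material
2 | allyl alcohol | C=CCO | starting material
3 | 4-(allyloxy)-4-oxobutanoic acid | OC(=O)CCC(=O)OCC=C | intermediate
4 | allyl 4-(imidazol-1-yl)-4-oxobutanoate | O=C(CCC(=O)OCC=C)n1ccnc1 | intermediate
5 | allyl 4-[methoxy(methyl)amino]-4-oxobutanoate | CON(C)C(=O)CCC(=O)OCC=C | intermediate
6 | vinylmagnesium bromide | C=C[Mg]Br | starting material
7 | allyl 4-oxohex-5-enoate | C=CC(=O)CCC(=O)OCC=C | intermediate
8 | allyl 4-oxo-3-(trifluoroacetyl)hex-5-enoate (racemic) | C=CC(=O)C(CC(=O)OCC=C)C(=O)C(F)(F)F | intermediate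
9 | allyl 3-diazo-4-oxohex-5-enoate | C=CC(=O)C(=[N+]=[N-])CC(=O)OCC=C | intermediate
10 | 3-methylbut-1-yne | CC(C)C#C | starting material
11 | chlorobis(cyclopentadienyl)[(E)-3-methylbut-1-enyl]zirconium | CC(C)/C=C/[Zr](Cl)(C1C=CC=C1)C1C=CC=C1 | intermediate
12 | (E)-1-iodo-3-methylbut-1-ene | CC(C)/C=C/I | intermediate
13 | trichloroethylene | ClC=C(Cl)Cl | starting material
14 | (E)-1,2-dichloro-1-methoxyethene | CO/C(Cl)=C\Cl | intermediate
15 | lithium methoxyacetylide | COC#C[Li] | intermediate
16 | (methoxyethynyl)zinc chloride | COC#C[Zn]Cl | intermediate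
17 | (E)-1-methoxy-5-methylhex-3-en-1-yne | COC#C/C=C/C(C)C | intermediate
18 | allyl 3-(oxomethylidene)pent-4-enoate (vinylketene) | C=CC(=C=O)CC(=O)OCC=C | intermediate
19 | allyl 2-[1-ethenyl-2-methoxy-3-[(E)-3-methylbut-1-enyl]-4-oxocyclobut-2-en-1-yl]acetate (racemic) | O=C1C(/C=C/C(C)C)=C(OC)C1(C=C)CC(=O)OCC=C | intermediate
20 | allyl (3E)-3-ethenyl-4-methoxy-5-[(E)-3-methylbut-1-enyl]-6-oxohexa-3,5-dienoate (dienylketene) | O=C=C(/C=C/C(C)C)/C(OC)=C(\C=C)CC(=O)OCC=C | intermediate
21 | allyl 2-[2-methoxy-3-[(E)-3-methylbut-1-enyl]-4-oxocyclohexa-1,5-dien-1-yl]acetate (cyclohexa-2,4-dienone) | O=C1CC=C(CC(=O)OCC=C)C(OC)=C1/C=C/C(C)C | intermediate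
22 | allyl 2-[4-hydroxy-2-methoxy-3-[(E)-3-methylbut-1-enyl]phenyl]acetate | C=CCOC(=O)Cc1ccc(O)c(/C=C/C(C)C)c1OC | intermediate
23 | allyl 2-[2-methoxy-4-(methoxymethoxy)-3-[(E)-3-methylbut-1-enyl]phenyl]acetate | C=CCOC(=O)Cc1ccc(OCOC)c(/C=C/C(C)C)c1OC | intermediate
24 | allyl 3-hydroxy-2-[2-methoxy-4-(methoxymethoxy)-3-[(E)-3-methylbut-1-enyl]phenyl]propanoate (racemic) | C=CCOC(=O)C(CO)c1ccc(OCOC)c(/C=C/C(C)C)c1OC | intermediate
25 | allyl 2-[2-methoxy-4-(methoxymethoxy)-3-[(E)-3-methylbut-1-enyl]phenyl]prop-2-enoate | C=CCOC(=O)C(=C)c1ccc(OCOC)c(/C=C/C(C)C)c1OC | intermediate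
26 | resorcinol | Oc1cccc(O)c1 | starting material
27 | 1,3-bis(methoxymethoxy)benzene | COCOc1cccc(OCOC)c1 | intermediate
28 | prenyl bromide (1-bromo-3-methylbut-2-ene) | CC(C)=CCBr | starting material
29 | 2-lithio-1,3-bis(methoxymethoxy)benzene | [Li]c1c(OCOC)cccc1OCOC | intermediate
30 | 1,3-bis(methoxymethoxy)-2-(3-methylbut-2-enyl)benzene | CC(C)=CCc1c(OCOC)cccc1OCOC | intermediate
31 | 2-[3,5-bis(methoxymethoxy)-4-(3-methylbut-2-enyl)phenyl]-4,4,5,5-tetramethyl-1,3,2-dioxaborolane | CC(C)=CCc1c(OCOC)cc(B2OC(C)(C)C(C)(C)O2)cc1OCOC | intermediate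
32 | 3,5-bis(methoxymethoxy)-4-(3-methylbut-2-enyl)phenol | CC(C)=CCc1c(OCOC)cc(O)cc1OCOC | intermediate
33 | 2-(hydroxymethyl)-3,5-bis(methoxymethoxy)-4-(3-methylbut-2-enyl)phenol | CC(C)=CCc1c(OCOC)cc(O)c(CO)c1OCOC | intermediate
34 | 6-hydroxy-2,4-bis(methoxymethoxy)-3-(3-methylbut-2-enyl)benzaldehyde | CC(C)=CCc1c(OCOC)cc(O)c(C=O)c1OCOC | intermediate
35 | allyl 3-[2-formyl-3,5-bis(methoxymethoxy)-4-(3-methylbut-2-enyl)phenoxy]-2-[2-methoxy-4-(methoxymethoxy)-3-[(E)-3-methylbut-1-enyl]phenyl]propanoate (racemic) | C=CCOC(=O)C(COc1cc(OCOC)c(CC=C(C)C)c(OCOC)c1C=O)c1ccc(OCOC)c(/C=C/C(C)C)c1OC | intermediate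
36 | allyl 4-hydroxy-3-[2-methoxy-4-(methoxymethoxy)-3-[(E)-3-methylbut-1-enyl]phenyl]-5,7-bis(methoxymethoxy)-6-(3-methylbut-2-enyl)chromane-3-carboxylate (racemic, both diastereomers) | C=CCOC(=O)C1(c2ccc(OCOC)c(/C=C/C(C)C)c2OC)COc2cc(OCOC)c(CC=C(C)C)c(OCOC)c2C1O | intermediate
37 | allyl 3-[2-methoxy-4-(methoxymethoxy)-3-[(E)-3-methylbut-1-enyl]phenyl]-5,7-bis(methoxymethoxy)-6-(3-methylbut-2-enyl)-4-oxochromane-3-carboxylate (racemic) | C=CCOC(=O)C1(c2ccc(OCOC)c(/C=C/C(C)C)c2OC)COc2cc(OCOC)c(CC=C(C)C)c(OCOC)c2C1=O | intermediate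
38 | (3S)-3-[2-methoxy-4-(methoxymethoxy)-3-[(E)-3-methylbut-1-enyl]phenyl]-5,7-bis(methoxymethoxy)-6-(3-methylbut-2-enyl)chroman-4-one | COc1c([C@H]2COc3cc(OCOC)c(CC=C(C)C)c(OCOC)c3C2=O)ccc(OCOC)c1/C=C/C(C)C | intermediate
39 | (3S)-5,7-dihydroxy-3-[4-hydroxy-2-methoxy-3-[(E)-3-methylbut-1-enyl]phenyl]-6-(3-methylbut-2-enyl)chroman-4-one (CNP0289142.1) | COc1c([C@H]2COc3cc(O)c(CC=C(C)C)c(O)c3C2=O)ccc(O)c1/C=C/C(C)C | target

**Step count**

Total: 18 steps. Longest linear sequence: 11 steps (steps 1, 2, 3, 4, 8, 9, 10, 15, 16, 17, 18).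

**Steps most likely to fail**

Step 8 (key step). After loss of N2 the acyl carbene may undergo 1,2-hydrogen shift from the neighbouring CH2 instead of vinyl migration. The vinylketene may dimerise or acylate the phenol already formed. The diazo group of 9 may also add to the acryloyl unit of a second molecule before irradiation, a weakness that also affects step 4. Fallback: ring B is assembled by arene metalation instead of benzannulation, setting out from 27 and 12 and coming back at 23, so that 9 and 17 are no longer needed. 27 is lithiated between its MOM ethers (n-BuLi, THF, 0 °C), transmetalated (ZnCl2) and coupled with 12 (Pd(PPh3)4) to give 1,3-bis(methoxymethoxy)-2-[(E)-3-methylbut-1-enyl]benzene F1. A second ortho-lithiation (n-BuLi, TMEDA, THF, −20 °C) and DMF give 2,4-bis(methoxymethoxy)-3-[(E)-3-methylbut-1-enyl]benzaldehyde F2. The MOM ether ortho to the formyl group is cleaved selectively with carbonyl assistance (dilute HCl, MeOH, 0 °C) to give 2-hydroxy-4-(methoxymethoxy)-3-[(E)-3-methylbut-1-enyl]benzaldehyde F3. Methylation (MeI, K2CO3, DMF) gives 2-methoxy-4-(methoxymethoxy)-3-[(E)-3-methylbut-1-enyl]benzaldehyde F4. Reductive cyanation with TosMIC (t-BuOK, DME, −40 °C; then MeOH, reflux) gives 2-[2-methoxy-4-(methoxymethoxy)-3-[(E)-3-methylbut-1-enyl]phenyl]acetonitrile F5. Hydrolysis (KOH, aq EtOH, reflux) gives 2-[2-methoxy-4-(methoxymethoxy)-3-[(E)-3-methylbut-1-enyl]phenyl]acetic acid F6, and O-allylation (allyl bromide, K2CO3, DMF) gives 23.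

Step 15. The phenoxide addition to the acrylate is reversible and may lose to anionic polymerisation of 25, or the aldol closure may reopen by retro-aldol reaction at room temperature. Fallback: the ether is made by substitution and the ring closed by kinetic aldol, setting out from 23 and 34 and coming back at 36. The formaldehyde aldol of step 10 is stopped at the alcohol ((CH2O)n, NaHCO3, DMSO, rt) and 24 is isolated. Mitsunobu etherification of 24 with 34 (PPh3, DIAD, toluene, 0 °C) gives 35, now isolated. LiN(SiMe3)2 (THF, −78 °C, cold AcOH quench) then closes the ring to 36 under kinetic control. This path makes no compound outside the list (F0).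

Step 17. Facial selectivity in the protonation may be poor, because the aryl group has only one ortho substituent to tell the enolate faces apart, and the product may lose configuration by proton exchange with the Meldrum's acid anion. Fallback: the stereocentre is set by reduction under dynamic kinetic resolution, setting out from 37 and coming back at 38. Achiral decarboxylative protonation (Pd(OAc)2, PPh3, HCO2H, Et3N, THF) gives racemic 3-[2-methoxy-4-(methoxymethoxy)-3-[(E)-3-methylbut-1-enyl]phenyl]-5,7-bis(methoxymethoxy)-6-(3-methylbut-2-enyl)chroman-4-one F7. Asymmetric transfer hydrogenation with RuCl(p-cymene)[(S,S)-TsDPEN] and HCO2H/Et3N, in which the enantiomers of F7 interconvert through the enol and hydride is delivered anti to the aryl group, should give the cis alcohol (3S,4S)-3-aryl-5,7-bis(methoxymethoxy)-6-(3-methylbut-2-enyl)chroman-4-ol F8; the catalyst antipode is chosen to match. Dess–Martin oxidation with pyridine buffer returns 38 without touching C3.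

**Further compounds**

F1 | step 8 | 1,3-bis(methoxymethoxy)-2-[(E)-3-methylbut-1-enyl]benzene | COCOc1cccc(OCOC)c1/C=C/C(C)C
F2 | step 8 | 2,4-bis(methoxymethoxy)-3-[(E)-3-methylbut-1-enyl]benzaldehyde | COCOc1ccc(C=O)c(OCOC)c1/C=C/C(C)C
F3 | step 8 | 2-hydroxy-4-(methoxymethoxy)-3-[(E)-3-methylbut-1-enyl]benzaldehyde | COCOc1ccc(C=O)c(O)c1/C=C/C(C)C
F4 | step 8 | 2-methoxy-4-(methoxymethoxy)-3-[(E)-3-methylbut-1-enyl]benzaldehyde | COCOc1ccc(C=O)c(OC)c1/C=C/C(C)C
F5 | step 8 | 2-[2-methoxy-4-(methoxymethoxy)-3-[(E)-3-methylbut-1-enyl]phenyl]acetonitrile | COCOc1ccc(CC#N)c(OC)c1/C=C/C(C)C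
F6 | step 8 | 2-[2-methoxy-4-(methoxymethoxy)-3-[(E)-3-methylbut-1-enyl]phenyl]acetic acid | COCOc1ccc(CC(=O)O)c(OC)c1/C=C/C(C)C
F0 | step 15 | none | none
F7 | step 17 | racemic 3-[2-methoxy-4-(methoxymethoxy)-3-[(E)-3-methylbut-1-enyl]phenyl]-5,7-bis(methoxymethoxy)-6-(3-methylbut-2-enyl)chroman-4-one | COc1c(C2COc3cc(OCOC)c(CC=C(C)C)c(OCOC)c3C2=O)ccc(OCOC)c1/C=C/C(C)C
F8 | step 17 | (3S,4S)-3-[2-methoxy-4-(methoxymethoxy)-3-[(E)-3-methylbut-1-enyl]phenyl]-5,7-bis(methoxymethoxy)-6-(3-methylbut-2-enyl)chroman-4-ol | COc1c([C@H]2COc3cc(OCOC)c(CC=C(C)C)c(OCOC)c3[C@H]2O)ccc(OCOC)c1/C=C/C(C)C
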